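**The leftover.** Starting material must be left over in violet and in blue even once the coupling partner is used up, because less coupling partner is charged than starting material. The runs do not read the coupling partner, so I assume one per product.

the same everywhere: starting material 20 mM

| charge | coupling partner | precatalyst | added ligand | temperature | remark | time |
|---|---|---|---|---|---|---|
| alder | 12 mM | 20 µM | 20 µM | 11 °C | run made earlier |  |
| larch | 12 mM | 20 µM | 78 µM | 25 °C | run made earlier |  |
| cedar | 12 mM | 30 µM | 39 µM | 11 °C | run made earlier |  |
| violet | 12.0 mM | 20 µM | 39 µM | 30 °C |  | 80 min |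
| blue | 12.0 mM | 20 µM | 39 µM | 5 °C |  | 80 min |

| run | time / min | catalyst intermediate B / % | catalyst intermediate A / % | starting material / % | product / % |
|---|---|---|---|---|---|
| alder | 20.0 | 0.6 | 0 | 95.6 | 3.5 |
| alder | 40.0 | 0 | 0 | 86.8 | 12.7 |
| alder | 60.0 | 0 | 0.2 | 77.1 | 22.4 |
| alder | 80.0 | 0 | 0.4 | 68.3 | 32.5 |
| alder | 90.0 | 0 | 0.2 | 63.9 | 36.6 |
| larch | 3.00 | 0.5 | 0 | 100.0 | 0.3 |
| larch | 6.00 | 0 | 0 | 98.3 | 1.6 |
| larch | 10.0 | 0 | 0.5 | 96.4 | 4.2 |
| larch | 20.0 | 0 | 0 | 87.5 | 12.4 |
| larch | 30.0 | 0 | 0 | 78.0 | 21.7 |
| cedar | 8.00 | 0.4 | 0 | 99.5 | 0.9 |
| cedar | 25.0 | 0.3 | 0 | 93.2 | 7.0 |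
| cedar | 40.0 | 0 | 0.2 | 85.2 | 14.5 |
| cedar | 60.0 | 0 | 0.3 | 74.1 | 25.6 |
| cedar | 90.0 | 0.1 | 0.7 | 59.7 | 39.9 |

(each reading ± 0.3 percentage points)

- which of these there is most of at the end, counted by the starting material in it, violet (starting material / product / catalyst intermediate B / catalyst intermediate A)
- which of these there is most of at the end, counted by the starting material in it, blue (starting material / product / catalyst intermediate B / catalyst intermediate A)
- amount of the one of these that there is most of at the end, in percent of the starting material charged, violet
- amount of the one of these that there is most of at the end, in percent of the starting material charged, blue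

- the analysis behind the earlier runs scatters by 0.3 percentage points, standard deviation

**The ledger.** I book the coupling partner, the limiting reagent, in fractions of the starting material charged. Its charge is 0.600. I call this the ceiling: coupling partner charged over starting material charged, the most product the flask can book. The first entry is the catalyst. If each catalyst holds or spends one coupling partner, that costs 1.00 × 10⁻³, far below the ceiling. The second entry is product, as far as the clock allows. The last entry is unused coupling partner.

**Violet's clock.** Larch gains 0.00930 min⁻¹ after a lag of 6.67 min. Cedar has more precatalyst and more ligand than alder, yet gains 0.00508 min⁻¹ against alder's 0.00495 min⁻¹. So I read ligand as a brake. Violet is warmer than larch and has less ligand, so I take larch's rate as its floor. At that rate the ceiling comes at 71.2 min, before 80 min. I expect violet's product just under 0.600.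

**Blue's clock.** I scale cedar to blue's precatalyst, which gives 0.00339 min⁻¹ at cedar's temperature. The step from there to larch, though larch has more ligand, I carry down to blue's temperature. That gives 0.00220 min⁻¹. Cedar's lag of 11.5 min stretches to 17.7 min. Blue's product then reaches 0.137, under the ceiling, which leaves starting material at 0.863.

The forecast, a little higher than I am on blue's starting material, gives product at 59.8 % in violet and starting material at 89 % in blue, with “so the coupling partner (12 mM, 60 %) runs out by about 30 min”.

**The result.** Violet ends with product at 59.3 %, and 0.991 % of its coupling partner remains. Blue ends with starting material at 86.9 %.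

    coupling partner + catalyst intermediate A → catalyst intermediate B (k = 16.0 M⁻¹ s⁻¹, Ea = 43.0 kJ mol⁻¹)
    starting material + free catalyst → catalyst intermediate A (k = 385 M⁻¹ s⁻¹, Ea = 37.0 kJ mol⁻¹)
    free catalyst + added ligand ⇌ idle complex, settled at all times (K = 2.26 × 10⁶ M⁻¹, ΔH = −41.0 kJ mol⁻¹)
    catalyst intermediate B → free catalyst + product (k = 0.583 s⁻¹, Ea = 71.0 kJ mol⁻¹)
    coupling partner + precatalyst → free catalyst + spent reagent (k = 0.0277 M⁻¹ s⁻¹, Ea = 43.0 kJ mol⁻¹)
    (constants at 5 °C)

**The neighbour.** Take violet with 7.2 mM of coupling partner. Its ceiling is 0.360, and larch's floor rate reaches that at 45.4 min, before 80 min. So I book product just under 0.360. The flask gives product 35.3 %, with 1.6 % of its coupling partner remaining, and starting material now exceeds product at 64.6 %.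

The data stem from a simulated flask with made-up constants, and the scatter is random.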